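**Retrosynthetic overview**

1. The target is a (2S)-flavanone: the ring B phenol is freed last by O-benzyl hydrogenolysis, and the C4 ketone is derived from a C4 methyl ether by DDQ hydride abstraction.
2. Key disconnection: ring C is cut at C3–C4 and O1–C2, giving a ring A salicylaldehyde dimethyl acetal and a ring B styrene, joined by an enantioselective [4+2] cycloaddition of an alkoxy ortho-quinone methide cation.
3. Feature used: ring C (O1–C2–C3–C4) is fused to the phenol-derived ring A, and C4 sits on C4a, para to the C7 methoxy group and ortho to O1, so C4 at the acetal level ionises to a cation delocalised from C4 through ring A to O1.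
4. The acetal comes from 2-hydroxy-3,4-dimethoxybenzaldehyde and trimethyl orthoformate; the styrene comes from 3-hydroxy-4,5-dimethoxybenzaldehyde by O-benzylation and Wittig methylenation.
5. Ring order: rings A and B are bought; ring C is the only ring made, in the key step, which also sets the single stereocentre C2.

Key step: step 4

Assumption: the sense of induction of the chiral acid cannot be predicted for this substrate pair. A first screen decides which enantiomer of the catalyst delivers C2 as S, and the configuration is to be checked on the final flavanone.

**Route**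

Step 1
Reactants: 1 3-hydroxy-4,5-dimethoxybenzaldehyde; 2 benzyl bromide
Product: 3 3-(benzyloxy)-4,5-dimethoxybenzaldehyde
Conditions: BnBr, K2CO3, DMF, rt
Reagents that add atoms: 2 benzyl bromide, BrCc1ccccc1
Why: Williamson ether synthesis, in which the phenoxide formed with K2CO3 displaces bromide from benzyl bromide by SN2 while the aldehyde and the methyl ethers are inert.

Step 2
Reactants: 3 3-(benzyloxy)-4,5-dimethoxybenzaldehyde; 4 methyltriphenylphosphonium bromide
Product: 6 1-(benzyloxy)-5-ethenyl-2,3-dimethoxybenzene, via methylenetriphenylphosphorane 5 (not isolated)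
Conditions: Ph3PCH3Br, KOtBu, THF, 0 °C to rt; product stored cold over a trace of BHT
Reagents that add atoms: 4 methyltriphenylphosphonium bromide, C[P+](c1ccccc1)(c1ccccc1)c1ccccc1.[Br-]
Why: Wittig methylenation, in which the non-stabilised ylide 5 adds to the aryl aldehyde and the oxaphosphetane collapses to the terminal styrene and triphenylphosphine oxide, with no alkene geometry to control and the benzyl ether untouched.

Step 3
Reactants: 7 2-hydroxy-3,4-dimethoxybenzaldehyde; 8 trimethyl orthoformate
Product: 9 6-(dimethoxymethyl)-2,3-dimethoxyphenol
Conditions: HC(OMe)3, MeOH, Amberlyst 15 (cat.), rt; filtered through NaHCO3, concentrated, azeotroped with toluene, used crude at once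
Reagents that add atoms: 8 trimethyl orthoformate, COC(OC)OC; methanol, CO
Why: Acid-catalysed acetalisation driven by the orthoformate as water scavenger, with the resin filtered off so that no acid stays with the ionisation-prone, electron-rich acetal, which is therefore not chromatographed.

Step 4
Reactants: 9 6-(dimethoxymethyl)-2,3-dimethoxyphenol; 6 1-(benzyloxy)-5-ethenyl-2,3-dimethoxybenzene
Product: 11 (2S,4S)-2-[3-(benzyloxy)-4,5-dimethoxyphenyl]-4,7,8-trimethoxychromane (2,4-cis), via oxocarbenium cation 10 (not isolated)
Conditions: IDPi (imidodiphosphorimidate from two BINOL units of like configuration, 3,5-bis(trifluoromethyl)phenyl at each C3 and C3', N-SO2CF3 on both imide nitrogens; 5 mol%, the enantiomer that gives (2S,4S)-11), 9 (1.5 equiv), 5 Å MS, toluene, −40 °C, slow addition of 6; Et3N quench at −40 °C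
Reagents that add atoms: none
Why: Proposed new method: the confined, strongly acidic imidodiphosphorimidate protonates an acetal oxygen of 9 and methanol leaves, giving cation 10, whose charge is shared by the C4 methoxy oxygen, the para C7 methoxy group and the ortho phenol and which stays ion-paired, and hydrogen-bonded through its phenol O–H, to the chiral anion. The CH2 terminus of styrene 6 attacks C4 while the phenol oxygen closes on the developing benzylic carbon, so ring C forms by an intermolecular inverse-electron-demand oxa-[4+2] closure in which the C3–C4 bond runs ahead of the O1–C2 bond. The closest known reaction types are the racemic acid-promoted [4+2] addition of salicylaldehyde-acetal-derived alkoxy ortho-quinone methide cations to styrenes, which gives 4-alkoxyflavans, and chiral Brønsted acid-catalysed cycloadditions of ortho-quinone methides with styrenes; their combination on this cation is not yet shown. The anion shields one face of C4 in 10 and so fixes C4, and the endo placement of ring B over the heterodiene relays this to C2, giving the 2,4-cis (2S,4S) adduct; C4 is erased in step 5, so only C2 has to be secured. Regiochemistry follows from polarity (nucleophilic CH2 to cationic C4, phenol oxygen to the aryl-stabilised carbon), the face at C2 from the confined anion, and chemoselectivity against styrene oligomerisation and re-ionisation of the adduct at C4 or C2 from the low temperature, the slow addition of 6 and the only moderate cation-stabilising power of the meta-oxygenated ring B.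

Step 5
Reactants: 11 (2S,4S)-2-[3-(benzyloxy)-4,5-dimethoxyphenyl]-4,7,8-trimethoxychromane
Product: 14 (2S)-2-[3-(benzyloxy)-4,5-dimethoxyphenyl]-7,8-dimethoxychroman-4-one, via C4 oxocarbenium cation 12 (not isolated), via C4 hemiketal 13 (not isolated)
Conditions: DDQ (1.2 equiv), CH2Cl2/pH 7 phosphate buffer (10:1), 0 °C
Reagents that add atoms: water, O
Why: DDQ oxidation of an electron-rich benzylic ether, the same hydride abstraction that cleaves p-methoxybenzyl ethers: the pseudo-axial C4–H of the cis isomer, aligned with ring A and activated by the para C7 methoxy group, O1 and the C4 methoxy group, is transferred to DDQ, water adds to cation 12 and hemiketal 13 loses methanol to the ketone, while C2–H on the less donating ring B, the plain benzyl ether and the C2 stereocentre should stay untouched under buffered conditions.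

Step 6
Reactants: 14 (2S)-2-[3-(benzyloxy)-4,5-dimethoxyphenyl]-7,8-dimethoxychroman-4-one
Product: 15 (2S)-2-(3-hydroxy-4,5-dimethoxyphenyl)-7,8-dimethoxychroman-4-one (target)
Conditions: H2 (1 atm), 10% Pd/C, EtOAc, rt, stopped at full conversion
Reagents that add atoms: none
Why: Catalytic hydrogenolysis of the benzyl aryl ether frees the ring B phenol under neutral conditions, where the vinylogous-ester-like C4 ketone and the C2–O1 bond reduce much more slowly and no ring opening to the chalcone can scramble C2, which stays S.

**Compound list**

1 | 3-hydroxy-4,5-dimethoxybenzaldehyde | COc1cc(C=O)cc(O)c1OC | starting material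
2 | benzyl bromide | BrCc1ccccc1 | starting material
3 | 3-(benzyloxy)-4,5-dimethoxybenzaldehyde | COc1cc(C=O)cc(OCc2ccccc2)c1OC | intermediate
4 | methyltriphenylphosphonium bromide | C[P+](c1ccccc1)(c1ccccc1)c1ccccc1.[Br-] | starting material
5 | methylenetriphenylphosphorane (ylide, not isolated) | C=P(c1ccccc1)(c1ccccc1)c1ccccc1 | intermediate
6 | 1-(benzyloxy)-5-ethenyl-2,3-dimethoxybenzene | COc1cc(C=C)cc(OCc2ccccc2)c1OC | intermediate
7 | 2-hydroxy-3,4-dimethoxybenzaldehyde | COc1ccc(C=O)c(O)c1OC | starting material
8 | trimethyl orthoformate | COC(OC)OC | starting material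
9 | 6-(dimethoxymethyl)-2,3-dimethoxyphenol | COc1ccc(C(OC)OC)c(O)c1OC | intermediate
10 | [(2-hydroxy-3,4-dimethoxyphenyl)methylidene](methyl)oxonium, the alkoxy ortho-quinone methide cation, ion-paired with the catalyst anion (not isolated) | COc1ccc(C=[O+]C)c(O)c1OC | intermediate
11 | (2S,4S)-2-[3-(benzyloxy)-4,5-dimethoxyphenyl]-4,7,8-trimethoxychromane (2,4-cis) | COc1cc([C@@H]2C[C@H](OC)c3ccc(OC)c(OC)c3O2)cc(OCc4ccccc4)c1OC | intermediate
12 | [(2S)-2-[3-(benzyloxy)-4,5-dimethoxyphenyl]-7,8-dimethoxychroman-4-ylidene](methyl)oxonium (C4 oxocarbenium cation, not isolated) | COc1cc([C@@H]2CC(=[O+]C)c3ccc(OC)c(OC)c3O2)cc(OCc4ccccc4)c1OC | intermediate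
13 | (2S)-2-[3-(benzyloxy)-4,5-dimethoxyphenyl]-4,7,8-trimethoxychroman-4-ol (C4 hemiketal, either C4 epimer, not isolated) | COc1cc([C@@H]2CC(O)(OC)c3ccc(OC)c(OC)c3O2)cc(OCc4ccccc4)c1OC | intermediate
14 | (2S)-2-[3-(benzyloxy)-4,5-dimethoxyphenyl]-7,8-dimethoxychroman-4-one | COc1cc([C@@H]2CC(=O)c3ccc(OC)c(OC)c3O2)cc(OCc4ccccc4)c1OC | intermediate
15 | (2S)-2-(3-hydroxy-4,5-dimethoxyphenyl)-7,8-dimethoxychroman-4-one | COc1cc([C@@H]2CC(=O)c3ccc(OC)c(OC)c3O2)cc(O)c1OC | target

**Step count**

Total steps: 6. Longest linear sequence: 5 steps (steps 1, 2, 4, 5, 6); step 3 feeds the convergent key step.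

**Steps most likely to fail**

Step 4 (the proposed new method). The ion pair may give low facial selectivity. The acid may also oligomerise the electron-rich styrene, and the adduct may re-ionise at C4 or C2 and lose material or C2 purity. The fallback uses known chemistry and sets out from aldehyde 3. Claisen–Schmidt condensation of 3 with commercial 1-(2-hydroxy-3,4-dimethoxyphenyl)ethanone (CC(=O)c1ccc(OC)c(OC)c1O; KOH, EtOH, rt) should give the chalcone (E)-3-[3-(benzyloxy)-4,5-dimethoxyphenyl]-1-(2-hydroxy-3,4-dimethoxyphenyl)prop-2-en-1-one F1. Intramolecular oxa-Michael cyclisation (NaOAc, EtOH, reflux, unreacted chalcone recycled) should give racemic 2-[3-(benzyloxy)-4,5-dimethoxyphenyl]-7,8-dimethoxychroman-4-one F2. Preparative HPLC on a polysaccharide chiral stationary phase then separates the (S)-enantiomer, which is 14, where the route is rejoined. The (R)-enantiomer can be returned to the chalcone–flavanone equilibrium with base and cycled again.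

Step 5. Hydride abstraction may occur at C2–H instead of C4–H. Cation 12 may also be oxidised further towards the flavone before water traps it, and the flavanone may open to the chalcone and lose C2 purity. The fallback sets out from 11 and replaces the one-step oxidation by hydrolysis and alcohol oxidation. Mild aqueous acid (p-TsOH cat., THF/H2O, rt) should exchange the C4 methoxy group for hydroxyl through the stabilised C4 cation, giving (2S)-2-[3-(benzyloxy)-4,5-dimethoxyphenyl]-7,8-dimethoxychroman-4-ol F3 as C4 epimers. Dess–Martin oxidation (NaHCO3, CH2Cl2, rt) of both epimers then converges on 14.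

Step 3. The hydrogen-bonded aldehyde, deactivated by the para methoxy group, may acetalise incompletely. The acetal may also shed methanol and oligomerise through the ortho-quinone methide while it is concentrated. The fallback sets out from 7 and gives up the stock acetal. Aldehyde 7, orthoformate 8 and styrene 6 are combined with the chiral acid in one flask, as in the racemic three-component form of this cycloaddition. Acetal 9 and cation 10 are then generated and consumed in place, and the route is rejoined at 11; no new compound is made.

**Further compounds**

F1 | step 4 | (E)-3-[3-(benzyloxy)-4,5-dimethoxyphenyl]-1-(2-hydroxy-3,4-dimethoxyphenyl)prop-2-en-1-one | COc1cc(/C=C/C(=O)c2ccc(OC)c(OC)c2O)cc(OCc2ccccc2)c1OC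
F2 | step 4 | racemic 2-[3-(benzyloxy)-4,5-dimethoxyphenyl]-7,8-dimethoxychroman-4-one | COc1cc(C2CC(=O)c3ccc(OC)c(OC)c3O2)cc(OCc4ccccc4)c1OC
F3 | step 5 | (2S)-2-[3-(benzyloxy)-4,5-dimethoxyphenyl]-7,8-dimethoxychroman-4-ol (C4 epimers) | COc1cc([C@@H]2CC(O)c3ccc(OC)c(OC)c3O2)cc(OCc4ccccc4)c1OC
F0 | step 3 | none | none
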